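**Plan**
- **Cuts, in retrosynthetic order:** the two O-acetyl masks; the C5–O bond of ring A; O1–C2 and C2–C3 of ring C, which leads back to a chalcone and then to an acetophenone plus isovanillin; the C6–OMe bond (flavone numbering, via a bromide); the C4–C4a acyl–aryl bond.
- **Forward:** ring A is bought as 2-methoxyresorcinol and receives the acetyl group, then bromine, then methoxyl. Ring B is bought as isovanillin. An aldol condensation joins the two, and ring C closes through the only hydroxyl ortho to the ketone.
- **Enabling feature:** in the 5-deoxyflavone, C5–H is the only C–H bond of ring A and lies peri to the C4 carbonyl oxygen of ring C. O, C4, C4a, C5 and a metal therefore complete a five-membered chelate, and the C5 oxygen can be added last by directed C–H oxygenation.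
- **Stereochemistry:** acerosin has no stereocentre. The C2 centre of the transient flavanone is racemic and is erased by dehydrogenation, and the E geometry of the chalcone is lost on ring closure.

Key step: step 7

Assumption (chemistry): the oxygen delivered to C5 is counted as coming from PhI(OCOCF3)2, although its trifluoroacetate ligands exchange with the solvent acid.

Step 1
Reactants: 1 2-methoxyresorcinol (2-methoxybenzene-1,3-diol)
Product: 3 2,4-dihydroxy-3-methoxyacetophenone, via ketiminium chloride 2 (not isolated)
Conditions: MeCN (1.5 equiv), ZnCl2 (0.5 equiv), HCl (g), Et2O, 0 °C to rt; then H2O, reflux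
Reagents that add atoms: acetonitrile, CC#N; water, O
Why: Houben–Hoesch acylation, in which the nitrilium-type electrophile attacks the position ortho to one hydroxyl and para to the other (C4 and C6 of 1 are equivalent by symmetry), the deactivated iminium salt 2 separates and cannot react twice, and hot water hydrolyses it to the ketone.

Step 2
Reactants: 3 2,4-dihydroxy-3-methoxyacetophenone
Product: 4 5-bromo-2,4-dihydroxy-3-methoxyacetophenone
Conditions: NBS (1.0 equiv), MeCN, 0 °C
Reagents that add atoms: N-bromosuccinimide, O=C1CCC(=O)N1Br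
Why: Electrophilic aromatic bromination, in which C5 is ortho to the C4 hydroxyl and para to the C2 hydroxyl whereas the only other ring C–H (C6) is meta to both and ortho to the acetyl group, so one equivalent of NBS in a polar solvent in the cold should take C5 before the methyl ketone can enolise.

Step 3
Reactants: 4 5-bromo-2,4-dihydroxy-3-methoxyacetophenone
Product: 5 2,4-dihydroxy-3,5-dimethoxyacetophenone
Conditions: NaOMe (25 wt % in MeOH, 6 equiv), CuBr (20 mol %), DMF, 110 °C, N2; then 2 M HCl
Reagents that add atoms: sodium methoxide, [Na+].[O-]C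
Why: Ullmann-type copper-catalysed exchange of an aryl bromide ortho to a phenoxide for methoxide, the reaction type that serves for 5-halovanillins, 5-haloacetovanillones and bromohydroxyflavones; the substrate reacts as its bis-phenoxide, which makes the ketone a poor electrophile and so holds back aldol self-condensation.

Step 4
Reactants: 5 2,4-dihydroxy-3,5-dimethoxyacetophenone; 6 isovanillin (3-hydroxy-4-methoxybenzaldehyde)
Product: 7 (E)-1-(2,4-dihydroxy-3,5-dimethoxyphenyl)-3-(3-hydroxy-4-methoxyphenyl)prop-2-en-1-one
Conditions: KOH (50 % aq, excess), EtOH, rt, N2; then 2 M HCl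
Reagents that add atoms: none
Why: Claisen–Schmidt condensation, for which concentrated alkali is needed because the ketone reacts as its bis-phenoxide, while the aldehyde stays electrophilic since the phenoxide of 6 is meta to the formyl group and 6 cannot enolise, and E1cB loss of water from the aldol gives the conjugated E-enone, as in the many direct preparations of 2',4'-dihydroxychalcones.

Step 5
Reactants: 7 the chalcone of step 4
Product: 9 7,3'-dihydroxy-6,8,4'-trimethoxyflavone [7-hydroxy-2-(3-hydroxy-4-methoxyphenyl)-6,8-dimethoxy-4H-chromen-4-one], via racemic flavanone 8 (not isolated)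
Conditions: I2 (10 mol %), DMSO, 125 °C
Reagents that add atoms: none
Why: Iodine-catalysed oxidative cyclisation of a 2'-hydroxychalcone in DMSO, in which the C2' hydroxyl, the only one ortho to the ketone, adds to the enone β-carbon (6-endo-trig oxa-Michael) to give flavanone 8 with a racemic and short-lived C2 centre, α-iodination at C3 and loss of hydrogen iodide then give the flavone while DMSO reoxidises iodide, and free phenols of this ring B type are known to survive iodine dehydrogenation of flavanones.

Step 6
Reactants: 9 7,3'-dihydroxy-6,8,4'-trimethoxyflavone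
Product: 10 7-acetoxy-2-(3-acetoxy-4-methoxyphenyl)-6,8-dimethoxy-4H-chromen-4-one
Conditions: Ac2O, pyridine, DMAP (cat.), rt
Reagents that add atoms: acetic anhydride, CC(=O)OC(C)=O
Why: DMAP-catalysed O-acetylation, in which neither phenol of 9 is chelated to the carbonyl, so both should acylate at room temperature even though the C7 hydroxyl sits between two methoxy groups, and the esters lower the electron density of rings A and B before the oxidant is met.

Step 7
Reactants: 10 7-acetoxy-2-(3-acetoxy-4-methoxyphenyl)-6,8-dimethoxy-4H-chromen-4-one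
Product: 12 acerosin 7,3'-diacetate [7-acetoxy-2-(3-acetoxy-4-methoxyphenyl)-5-hydroxy-6,8-dimethoxy-4H-chromen-4-one], via C5 trifluoroacetate 11 (not isolated)
Conditions: [RuCl2(p-cymene)]2 (5 mol %), PhI(OCOCF3)2 (1.5 equiv, in portions), CF3CO2H/(CF3CO)2O, 70 °C; then H2O/THF, rt
Reagents that add atoms: [bis(trifluoroacetoxy)iodo]benzene, O=C(OI(OC(=O)C(F)(F)F)c1ccccc1)C(F)(F)F
Why: Trifluoroacetate replaces chloride on divalent ruthenium, the C4 carbonyl oxygen binds the metal, and carboxylate-assisted concerted metalation–deprotonation of the peri C5–H bond gives a five-membered ruthenacycle (Ru, O, C4, C4a, C5). PhI(OCOCF3)2 oxidises it to tetravalent ruthenium, C–O reductive elimination releases trifluoroacetate 11 and divalent ruthenium, and water then cleaves 11 at its acyl carbon to 12, whose new hydroxyl is hydrogen-bonded to the carbonyl. The closest known reaction type is the ketone-directed ruthenium-catalysed ortho C–H oxygenation of aryl ketones, which has been applied to chromones and flavones at C5. One C5–O bond forms; no ring closes and no stereocentre arises. Site selectivity is needed against C3–H and the three ring B C–H bonds: C5–H is the only C–H on ring A and the only one that can share a five-membered chelate with the carbonyl oxygen (C3 would need a four-membered one, and ring B is out of reach). Chemoselectivity against direct arene oxidation by the trivalent iodine reagent rests on the two acetates and on partial O-protonation of the pyrone in the acid, while the anhydride keeps the new oxygen esterified as long as oxidant is present, so that the para C5–O/C8–OMe pair cannot collapse to a quinone; any acetate-to-trifluoroacetate exchange is harmless because step 8 removes either ester.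

Step 8
Reactants: 12 acerosin 7,3'-diacetate
Product: 13 acerosin (5,7,3'-trihydroxy-6,8,4'-trimethoxyflavone)
Conditions: K2CO3 (3 equiv), MeOH, 0 °C to rt, N2; then 1 M HCl
Reagents that add atoms: none
Why: Base-mediated transesterification of aryl acetates (Zemplén-type methanolysis), in which the phenoxides are good leaving groups, so both esters should fall at or below room temperature while the methyl ethers and the γ-pyrone stay intact, exclusion of air guards the electron-rich phenoxides, and acidification returns the free triphenol.

**Compound list**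
1 | 2-methoxyresorcinol (2-methoxybenzene-1,3-diol) | COc1c(O)cccc1O | starting material
2 | 1-(2,4-dihydroxy-3-methoxyphenyl)ethan-1-iminium chloride (formed in the flask) | CC(=[NH2+])c1ccc(O)c(OC)c1O.[Cl-] | intermediate
3 | 2,4-dihydroxy-3-methoxyacetophenone | CC(=O)c1ccc(O)c(OC)c1O | intermediate
4 | 5-bromo-2,4-dihydroxy-3-methoxyacetophenone | CC(=O)c1cc(Br)c(O)c(OC)c1O | intermediate
5 | 2,4-dihydroxy-3,5-dimethoxyacetophenone | CC(=O)c1cc(OC)c(O)c(OC)c1O | intermediate
6 | isovanillin (3-hydroxy-4-methoxybenzaldehyde) | COc1ccc(C=O)cc1O | starting material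
7 | (E)-1-(2,4-dihydroxy-3,5-dimethoxyphenyl)-3-(3-hydroxy-4-methoxyphenyl)prop-2-en-1-one | COc1ccc(/C=C/C(=O)c2cc(OC)c(O)c(OC)c2O)cc1O | intermediate
8 | racemic 7-hydroxy-2-(3-hydroxy-4-methoxyphenyl)-6,8-dimethoxychroman-4-one (formed in the flask, C2 racemic) | COc1ccc(C2CC(=O)c3cc(OC)c(O)c(OC)c3O2)cc1O | intermediate
9 | 7-hydroxy-2-(3-hydroxy-4-methoxyphenyl)-6,8-dimethoxy-4H-chromen-4-one | COc1ccc(-c2cc(=O)c3cc(OC)c(O)c(OC)c3o2)cc1O | intermediate
10 | 7-acetoxy-2-(3-acetoxy-4-methoxyphenyl)-6,8-dimethoxy-4H-chromen-4-one | COc1ccc(-c2cc(=O)c3cc(OC)c(OC(C)=O)c(OC)c3o2)cc1OC(C)=O | intermediate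
11 | 7-acetoxy-2-(3-acetoxy-4-methoxyphenyl)-6,8-dimethoxy-5-(trifluoroacetoxy)-4H-chromen-4-one (formed in the flask) | COc1ccc(-c2cc(=O)c3c(OC(=O)C(F)(F)F)c(OC)c(OC(C)=O)c(OC)c3o2)cc1OC(C)=O | intermediate
12 | acerosin 7,3'-diacetate | COc1ccc(-c2cc(=O)c3c(O)c(OC)c(OC(C)=O)c(OC)c3o2)cc1OC(C)=O | intermediate
13 | acerosin | COc1ccc(-c2cc(=O)c3c(O)c(OC)c(O)c(OC)c3o2)cc1O | target

Total step count: 8. Longest linear sequence: 8 (1 to 13; isovanillin 6 enters as bought).

**Steps most likely to fail**

(a) Step 7.
- **Risk:** metalation next to the C6 methoxy group may be slow. Single-electron oxidation of the alkoxy-rich rings by the trivalent iodine reagent, or oxidative demethylation across C5/C8 once the new oxygen is unmasked, could then outrun catalytic turnover.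
- **Fallback:** the C5 oxygen is brought in through a halogen placed on ring A before ring C exists, with no C–H metalation at all. It sets out from 5 and comes back at 13. NBS in MeCN should brominate the one ring position that is left, ortho and para to the two methoxy groups, to give 6-bromo-2,4-dihydroxy-3,5-dimethoxyacetophenone F1. Condensation with 6 in KOH/EtOH should give the bromochalcone F2. I2 in DMSO should close it through its only ortho hydroxyl to 5-bromo-7,3'-dihydroxy-6,8,4'-trimethoxyflavone F3. NaOMe/CuBr in DMF should replace the bromide, activated by the ortho carbonyl, to give 7,3'-dihydroxy-5,6,8,4'-tetramethoxyflavone F4. BCl3 in CH2Cl2 at low temperature, anchored on the C4 carbonyl, should cleave only the peri C5 methyl ether and deliver 13.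

(b) Step 4.
- **Risk:** enolisation of the doubly deprotonated ketone may be sluggish, leaving time for air oxidation of the phenoxides and Cannizzaro disproportionation of the aldehyde.
- **Fallback:** the charge is removed by masking. It sets out from 5 and 6 and comes back at 9. BnBr/K2CO3 in acetone should alkylate only the unchelated C4 hydroxyl of 5 to give 4-benzyloxy-2-hydroxy-3,5-dimethoxyacetophenone F5, and should convert 6 into 3-benzyloxy-4-methoxybenzaldehyde F6. With only the chelated phenol left, KOH/EtOH should give the dibenzyl chalcone F7. I2 in DMSO should give 7,3'-bis(benzyloxy)-6,8,4'-trimethoxyflavone F8. Hydrogenolysis (H2, Pd/C, EtOAc/MeOH, rt) should return 9 with the C2–C3 double bond intact.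

(c) Step 3.
- **Risk:** protodebromination of the electron-rich bromophenoxide and base-induced condensation of the methyl ketone may compete during the long heating in methoxide.
- **Fallback:** the C–O bond is made by oxidation of a boronate and the methyl group is added afterwards, all under mild base. It sets out from 4 and comes back at 5. BnBr/K2CO3 in DMF at 60 °C should give 2,4-bis(benzyloxy)-5-bromo-3-methoxyacetophenone F9. Miyaura borylation (B2pin2, PdCl2(dppf), KOAc, dioxane, 90 °C) should give the pinacol boronate F10. H2O2/NaOH in THF at 0 °C should give 2,4-bis(benzyloxy)-5-hydroxy-3-methoxyacetophenone F11. MeI/K2CO3 in acetone should give 2,4-bis(benzyloxy)-3,5-dimethoxyacetophenone F12. H2 over Pd/C in EtOAc should free both phenols and return 5.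

**Further compounds**
F1 | step 7 | 6-bromo-2,4-dihydroxy-3,5-dimethoxyacetophenone | CC(=O)c1c(Br)c(OC)c(O)c(OC)c1O
F2 | step 7 | (E)-1-(2-bromo-4,6-dihydroxy-3,5-dimethoxyphenyl)-3-(3-hydroxy-4-methoxyphenyl)prop-2-en-1-one | COc1ccc(/C=C/C(=O)c2c(Br)c(OC)c(O)c(OC)c2O)cc1O
F3 | step 7 | 5-bromo-7-hydroxy-2-(3-hydroxy-4-methoxyphenyl)-6,8-dimethoxy-4H-chromen-4-one | COc1ccc(-c2cc(=O)c3c(Br)c(OC)c(O)c(OC)c3o2)cc1O
F4 | step 7 | 7-hydroxy-2-(3-hydroxy-4-methoxyphenyl)-5,6,8-trimethoxy-4H-chromen-4-one | COc1ccc(-c2cc(=O)c3c(OC)c(OC)c(O)c(OC)c3o2)cc1O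
F5 | step 4 | 4-benzyloxy-2-hydroxy-3,5-dimethoxyacetophenone | CC(=O)c1cc(OC)c(OCc2ccccc2)c(OC)c1O
F6 | step 4 | 3-benzyloxy-4-methoxybenzaldehyde | COc1ccc(C=O)cc1OCc1ccccc1
F7 | step 4 | (E)-1-(4-benzyloxy-2-hydroxy-3,5-dimethoxyphenyl)-3-(3-benzyloxy-4-methoxyphenyl)prop-2-en-1-one | COc1ccc(/C=C/C(=O)c2cc(OC)c(OCc3ccccc3)c(OC)c2O)cc1OCc1ccccc1
F8 | step 4 | 7-benzyloxy-2-(3-benzyloxy-4-methoxyphenyl)-6,8-dimethoxy-4H-chromen-4-one | COc1ccc(-c2cc(=O)c3cc(OC)c(OCc4ccccc4)c(OC)c3o2)cc1OCc1ccccc1
F9 | step 3 | 2,4-bis(benzyloxy)-5-bromo-3-methoxyacetophenone | CC(=O)c1cc(Br)c(OCc2ccccc2)c(OC)c1OCc1ccccc1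
F10 | step 3 | 2,4-bis(benzyloxy)-3-methoxy-5-(4,4,5,5-tetramethyl-1,3,2-dioxaborolan-2-yl)acetophenone | CC(=O)c1cc(B2OC(C)(C)C(C)(C)O2)c(OCc2ccccc2)c(OC)c1OCc1ccccc1
F11 | step 3 | 2,4-bis(benzyloxy)-5-hydroxy-3-methoxyacetophenone | CC(=O)c1cc(O)c(OCc2ccccc2)c(OC)c1OCc1ccccc1
F12 | step 3 | 2,4-bis(benzyloxy)-3,5-dimethoxyacetophenone | CC(=O)c1cc(OC)c(OCc2ccccc2)c(OC)c1OCc1ccccc1
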